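**Plan**
- The retrosynthesis first cuts the depside ester bond between the ring A carboxyl and the 4-oxygen of ring B. It then cuts the ring A C6–CH2 bond of the 2-oxopentyl arm.
- The enabling feature: C6 is the only C–H next to the C1 carboxyl of ring A, because C2 carries oxygen. The C1 carboxyl together with the C6 CH2–CO–propyl arm is a ring-opened 3-propylisocoumarin.
- Forward: acid 3 and the butyryl sulfoxonium ylide 7 are annulated to isocoumarin 9, which is the only ring built in the route.
- The lactone is then opened, the ketone is masked as a dioxolane, the acid is esterified with the ring B phenol 14, and the ketal and benzyl groups are removed.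
- The target has no stereocenter, so no stereocontrol is needed.

Key step: step 4

Assumption: ring B is bought as 2,4-dihydroxy-6-propylbenzoic acid (divarinic acid), sold as a fine chemical; because such resorcylic acids decarboxylate on heating, it is handled only at room temperature.

**Step 1**
Reactants: 1 2-hydroxy-4-methoxybenzoic acid
Product: 2 benzyl 2-(benzyloxy)-4-methoxybenzoate
Conditions: BnBr, K2CO3, DMF, 60 °C
Reagents that add atoms: benzyl bromide, BrCc1ccccc1
Why: Williamson-type SN2 benzylation of both the carboxylate and the chelated phenoxide should cap the two acidic oxygens in one operation.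

**Step 2**
Reactants: 2 benzyl 2-(benzyloxy)-4-methoxybenzoate
Product: 3 2-(benzyloxy)-4-methoxybenzoic acid
Conditions: NaOH, MeOH/THF/H2O, 65 °C; then 1 M HCl
Reagents that add atoms: sodium hydroxide, [Na+].[OH-]
Why: Saponification (acyl-oxygen ester hydrolysis) should free the carboxyl, while the benzyl aryl ether and the methyl ether are inert to hydroxide.

**Step 3**
Reactants: 4 trimethylsulfoxonium iodide; 5 butanoyl chloride
Product: 7 dimethylsulfoxonium 2-oxopentylide (1-[dimethyl(oxo)-λ6-sulfanylidene]pentan-2-one), via dimethylsulfoxonium methylide 6 (not isolated)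
Conditions: KOC(CH3)3, THF, reflux; then 5, 0 °C to rt
Reagents that add atoms: none
Why: Deprotonation gives the Corey–Chaykovsky methylide, whose C-acylation by the acid chloride, followed by deprotonation by a second equivalent of methylide, should give the stabilized β-keto sulfoxonium ylide.

**Step 4**
Reactants: 3 2-(benzyloxy)-4-methoxybenzoic acid; 7 dimethylsulfoxonium 2-oxopentylide
Product: 9 8-(benzyloxy)-6-methoxy-3-propyl-1H-isochromen-1-one, via keto acid 8 (not isolated)
Conditions: [(C5Me5)RhCl2]2 (4 mol %), AgSbF6 (16 mol %), NaOAc (30 mol %), ClCH2CH2Cl, 100 °C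
Reagents that add atoms: none
Why: Carboxylate-assisted concerted metalation–deprotonation by the cationic (C5Me5)Rh species (trivalent rhodium) at C6 of 3 should give a five-membered rhodacycle; ylide 7 then binds through carbon, loses dimethyl sulfoxide to form a rhodium carbene, and 1,1-migratory insertion of the aryl group makes the C6–CH bond. Protodemetalation releases keto acid 8 and returns the catalyst, so no external oxidant is needed. The ring closes by 6-exo-trig addition of the carboxyl oxygen to the ketone carbonyl, and loss of water from the lactol gives the conjugated pyranone of 9. The closest known reaction type is the ortho C–H acylmethylation and annulation of benzoic acids and N-methoxybenzamides with sulfoxonium ylides under trivalent rhodium, which gives 3-substituted isocoumarins. No stereocenter is formed. The step needs site selectivity and mono-alkylation: C6 is the only C–H ortho to the carboxylate because C2 carries the benzyloxy group, and lactonization removes the directing carboxylate after one insertion.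

**Step 5**
Reactants: 9 8-(benzyloxy)-6-methoxy-3-propyl-1H-isochromen-1-one
Product: 8 2-(benzyloxy)-4-methoxy-6-(2-oxopentyl)benzoic acid
Conditions: KOH, EtOH/H2O, 70 °C; then 1 M HCl, 0 °C, to pH 3
Reagents that add atoms: potassium hydroxide, [K+].[OH-]
Why: Saponification of the enol lactone should expel an enolate that ketonizes, and cold, mild acidification should deliver the open keto acid without acid-driven reclosure.

**Step 6**
Reactants: 8 2-(benzyloxy)-4-methoxy-6-(2-oxopentyl)benzoic acid
Product: 10 prop-2-en-1-yl 2-(benzyloxy)-4-methoxy-6-(2-oxopentyl)benzoate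
Conditions: allyl bromide, KHCO3, DMF, rt
Reagents that add atoms: allyl bromide, C=CCBr
Why: SN2 O-alkylation of the carboxylate uses the acid as a nucleophile, so the lactone cannot reclose as it would on acyl activation, and hydrogen carbonate is too weak a base to enolize the benzylic ketone.

**Step 7**
Reactants: 10 prop-2-en-1-yl 2-(benzyloxy)-4-methoxy-6-(2-oxopentyl)benzoate
Product: 11 prop-2-en-1-yl 2-(benzyloxy)-4-methoxy-6-[(2-propyl-1,3-dioxolan-2-yl)methyl]benzoate
Conditions: Me3SiOCH2CH2OSiMe3, Me3SiOTf (5 mol %), CH2Cl2, −78 to −20 °C; then pyridine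
Reagents that add atoms: 1,2-bis(trimethylsilyloxy)ethane, C[Si](C)(C)OCCO[Si](C)(C)C
Why: Noyori ketalization is aprotic and runs cold, so the unhindered dialkyl ketone should be masked as its dioxolane before any acid-promoted enol lactonization back to 9 can compete.

**Step 8**
Reactants: 11 prop-2-en-1-yl 2-(benzyloxy)-4-methoxy-6-[(2-propyl-1,3-dioxolan-2-yl)methyl]benzoate
Product: 12 2-(benzyloxy)-4-methoxy-6-[(2-propyl-1,3-dioxolan-2-yl)methyl]benzoic acid
Conditions: Pd(PPh3)4 (5 mol %), morpholine, THF, rt; pH 5 phosphate buffer work-up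
Reagents that add atoms: none
Why: Tsuji–Trost deallylation with zerovalent palladium cleaves the O–allyl bond through a π-allyl complex trapped by morpholine, so the hindered 2,6-disubstituted carboxyl is freed under neutral conditions that spare the ketal and the benzyl ether.

**Step 9**
Reactants: 13 2,4-dihydroxy-6-propylbenzoic acid
Product: 14 benzyl 2,4-dihydroxy-6-propylbenzoate
Conditions: BnBr, KHCO3, DMF, rt
Reagents that add atoms: benzyl bromide, BrCc1ccccc1
Why: Chemoselective SN2 alkylation of the carboxylate should occur because hydrogen carbonate deprotonates the acid but not the phenols to any useful extent.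

**Step 10**
Reactants: 12 2-(benzyloxy)-4-methoxy-6-[(2-propyl-1,3-dioxolan-2-yl)methyl]benzoic acid; 14 benzyl 2,4-dihydroxy-6-propylbenzoate
Product: 15 benzyl 4-({2-(benzyloxy)-4-methoxy-6-[(2-propyl-1,3-dioxolan-2-yl)methyl]benzoyl}oxy)-2-hydroxy-6-propylbenzoate
Conditions: DCC, DMAP (20 mol %), CH2Cl2, 0 °C to rt
Reagents that add atoms: none
Why: Steglich esterification through the acylpyridinium should acylate the free 4-hydroxyl of 14 selectively, since the 2-hydroxyl is hydrogen-bonded to the ester carbonyl and flanked by it, and the basic medium spares the ketal.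

**Step 11**
Reactants: 15 benzyl 4-({2-(benzyloxy)-4-methoxy-6-[(2-propyl-1,3-dioxolan-2-yl)methyl]benzoyl}oxy)-2-hydroxy-6-propylbenzoate
Product: 16 benzyl 4-{[2-(benzyloxy)-4-methoxy-6-(2-oxopentyl)benzoyl]oxy}-2-hydroxy-6-propylbenzoate
Conditions: 1 M HCl, THF, rt
Reagents that add atoms: water, O
Why: Acid-catalyzed ketal hydrolysis through the oxocarbenium ion should return the ketone at room temperature, where aryl and benzyl esters and benzyl ethers are stable to dilute acid.

**Step 12**
Reactants: 16 benzyl 4-{[2-(benzyloxy)-4-methoxy-6-(2-oxopentyl)benzoyl]oxy}-2-hydroxy-6-propylbenzoate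
Product: 17 4-{[2-hydroxy-4-methoxy-6-(2-oxopentyl)benzoyl]oxy}-2-hydroxy-6-propylbenzoic acid
Conditions: H2 (1 atm), 10% Pd/C, EtOAc, rt
Reagents that add atoms: none
Why: Catalytic hydrogenolysis should cleave the benzyl ether and the benzyl ester as toluene, leaving the non-benzylic dialkyl ketone, the aryl ester and both arenes untouched.

**Compound list**
1 | 2-hydroxy-4-methoxybenzoic acid | COc1ccc(C(=O)O)c(O)c1 | starting material
2 | benzyl 2-(benzyloxy)-4-methoxybenzoate | COc1ccc(C(=O)OCc2ccccc2)c(OCc2ccccc2)c1 | intermediate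
3 | 2-(benzyloxy)-4-methoxybenzoic acid | COc1ccc(C(=O)O)c(OCc2ccccc2)c1 | intermediate
4 | trimethylsulfoxonium iodide | C[S+](C)(C)=O.[I-] | starting material
5 | butanoyl chloride | CCCC(=O)Cl | starting material
6 | dimethylsulfoxonium methylide | C=S(C)(C)=O | intermediate (not isolated)
7 | dimethylsulfoxonium 2-oxopentylide (1-[dimethyl(oxo)-λ6-sulfanylidene]pentan-2-one) | CCCC(=O)C=S(C)(C)=O | intermediate
8 | 2-(benzyloxy)-4-methoxy-6-(2-oxopentyl)benzoic acid | CCCC(=O)Cc1cc(OC)cc(OCc2ccccc2)c1C(=O)O | intermediate (passed through in step 4, isolated in step 5)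
9 | 8-(benzyloxy)-6-methoxy-3-propyl-1H-isochromen-1-one | CCCC1=Cc2cc(OC)cc(OCc3ccccc3)c2C(=O)O1 | intermediate
10 | prop-2-en-1-yl 2-(benzyloxy)-4-methoxy-6-(2-oxopentyl)benzoate | CCCC(=O)Cc1cc(OC)cc(OCc2ccccc2)c1C(=O)OCC=C | intermediate
11 | prop-2-en-1-yl 2-(benzyloxy)-4-methoxy-6-[(2-propyl-1,3-dioxolan-2-yl)methyl]benzoate | CCCC1(Cc2cc(OC)cc(OCc3ccccc3)c2C(=O)OCC=C)OCCO1 | intermediate
12 | 2-(benzyloxy)-4-methoxy-6-[(2-propyl-1,3-dioxolan-2-yl)methyl]benzoic acid | CCCC1(Cc2cc(OC)cc(OCc3ccccc3)c2C(=O)O)OCCO1 | intermediate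
13 | 2,4-dihydroxy-6-propylbenzoic acid | CCCc1cc(O)cc(O)c1C(=O)O | starting material
14 | benzyl 2,4-dihydroxy-6-propylbenzoate | CCCc1cc(O)cc(O)c1C(=O)OCc1ccccc1 | intermediate
15 | benzyl 4-({2-(benzyloxy)-4-methoxy-6-[(2-propyl-1,3-dioxolan-2-yl)methyl]benzoyl}oxy)-2-hydroxy-6-propylbenzoate | CCCC1(Cc2cc(OC)cc(OCc3ccccc3)c2C(=O)Oc2cc(O)c(C(=O)OCc3ccccc3)c(CCC)c2)OCCO1 | intermediate
16 | benzyl 4-{[2-(benzyloxy)-4-methoxy-6-(2-oxopentyl)benzoyl]oxy}-2-hydroxy-6-propylbenzoate | CCCC(=O)Cc1cc(OC)cc(OCc2ccccc2)c1C(=O)Oc1cc(O)c(C(=O)OCc2ccccc2)c(CCC)c1 | intermediate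
17 | 4-{[2-hydroxy-4-methoxy-6-(2-oxopentyl)benzoyl]oxy}-2-hydroxy-6-propylbenzoic acid | CCCC(=O)Cc1cc(OC)cc(O)c1C(=O)Oc1cc(O)c(C(=O)O)c(CCC)c1 | target

**Step count**
Total: 12 steps. Longest linear sequence: 10 steps (1, 2, 4, 5, 6, 7, 8, 10, 11, 12); steps 3 and 9 are one-step branches.

**Steps most likely to fail**

Step 4. Protodecarboxylation of the electron-rich ortho-alkoxybenzoic acid, or carbene O–H insertion that esterifies the acid with the ylide, may outrun C–H metalation. The fallback sets out from acid 3 and comes back to the route at isocoumarin 9. Acid 3 is converted with (COCl)2 and catalytic DMF, then MeONH2·HCl and K2CO3, into 2-(benzyloxy)-N,4-dimethoxybenzamide F1. The N-methoxyamide is a stronger directing group that can neither decarboxylate nor be O-alkylated by the carbene. F1 and ylide 7, with [(C5Me5)RhCl2]2, AgSbF6 and Zn(OTf)2 in a fluorinated alcohol, should undergo the same C6 acylmethylation. Under these acidic conditions the keto amide should lactonize with loss of O-methylhydroxylamine to give 9.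

Step 10. Acylation at the doubly ortho-substituted carboxyl may be slow enough for the O-acylisourea to rearrange to the N-acylurea, or for the ketal oxygen to intercept the activated acyl group. The fallback sets out from acid 12 and comes back at depside 15. Acid 12 is treated with cyanuric fluoride and pyridine in CH2Cl2 at −10 °C to give 2-(benzyloxy)-4-methoxy-6-[(2-propyl-1,3-dioxolan-2-yl)methyl]benzoyl fluoride F2. This is a small, isolable acyl donor that tolerates hindrance and has no rearrangement pathway. F2 is then added to the 4-phenoxide of 14, formed with K2CO3 in MeCN, which should give 15 by direct acyl substitution.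

Step 11. Under the acid needed for ketal hydrolysis, the liberated ketone may enolize and lactonize onto the aryl ester, cleaving the depside back into an isocoumarin and phenol 14. The fallback sets out from keto ester 10 and comes back at target 17, with no acid used after the depside bond is made.
- Ketone 10 is ketalized with the bis-trimethylsilyl ether of 1,2-benzenedimethanol and catalytic Me3SiOTf in CH2Cl2 at −78 °C. This gives prop-2-en-1-yl 2-(benzyloxy)-4-methoxy-6-[(3-propyl-1,5-dihydro-2,4-benzodioxepin-3-yl)methyl]benzoate F3, a ketal with two benzylic C–O bonds.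
- Deallylation with Pd(PPh3)4 and morpholine gives 2-(benzyloxy)-4-methoxy-6-[(3-propyl-1,5-dihydro-2,4-benzodioxepin-3-yl)methyl]benzoic acid F4.
- DCC/DMAP coupling with 14 gives benzyl 4-({2-(benzyloxy)-4-methoxy-6-[(3-propyl-1,5-dihydro-2,4-benzodioxepin-3-yl)methyl]benzoyl}oxy)-2-hydroxy-6-propylbenzoate F5.
- A single hydrogenolysis (H2, Pd/C, EtOAc) should then cleave the benzyl ether, the benzyl ester and both benzylic C–O bonds of the ketal, releasing the ketone and giving 17 under neutral conditions.

**Further compounds**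
F1 | step 4 | 2-(benzyloxy)-N,4-dimethoxybenzamide | CONC(=O)c1ccc(OC)cc1OCc1ccccc1
F2 | step 10 | 2-(benzyloxy)-4-methoxy-6-[(2-propyl-1,3-dioxolan-2-yl)methyl]benzoyl fluoride | CCCC1(Cc2cc(OC)cc(OCc3ccccc3)c2C(F)=O)OCCO1
F3 | step 11 | prop-2-en-1-yl 2-(benzyloxy)-4-methoxy-6-[(3-propyl-1,5-dihydro-2,4-benzodioxepin-3-yl)methyl]benzoate | CCCC1(Cc2cc(OC)cc(OCc3ccccc3)c2C(=O)OCC=C)OCc2ccccc2CO1
F4 | step 11 | 2-(benzyloxy)-4-methoxy-6-[(3-propyl-1,5-dihydro-2,4-benzodioxepin-3-yl)methyl]benzoic acid | CCCC1(Cc2cc(OC)cc(OCc3ccccc3)c2C(=O)O)OCc2ccccc2CO1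
F5 | step 11 | benzyl 4-({2-(benzyloxy)-4-methoxy-6-[(3-propyl-1,5-dihydro-2,4-benzodioxepin-3-yl)methyl]benzoyl}oxy)-2-hydroxy-6-propylbenzoate | CCCC1(Cc2cc(OC)cc(OCc3ccccc3)c2C(=O)Oc2cc(O)c(C(=O)OCc3ccccc3)c(CCC)c2)OCc2ccccc2CO1
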